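The route rests on cutting ring C at C3–C4, a bond between two oxygenated carbons (C3–OH, C4=O) that can both start as aldehydes. C2, which bears O1, the ring B aryl group and C3, maps onto the carbinol carbon of 4-hydroxymandelic acid and is joined to the ring A phenol oxygen by Mitsunobu inversion. The precursor is therefore a dialdehyde: the formyl group on C4a of ring A and an (R)-2-aryloxy-2-arylacetaldehyde linked through O1, with the (R)-1-arylethyl group already on C6. One SmI2 pinacol cyclisation should form C3–C4, close ring C and set C3 and C4 as a cis diol trans to the C2 aryl group.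

Key step: step 10

Remark: flavanone numbering is used throughout; (S)-4-hydroxymandelic acid is taken as a purchasable single enantiomer, and the hand of the P,N ligand in step 3 is to be fixed by a test hydrogenation so that the (R)-diarylethane results.

Step 1
Reactants: 1 3,5-dimethoxyphenol
Product: 2 (3,5-dimethoxyphenoxy)triisopropylsilane
Conditions: TIPSCl, imidazole, DMF, rt
Reagents that add atoms: triisopropylsilyl chloride, CC(C)[Si](Cl)(C(C)C)C(C)C
Why: Silyl ether formation masks the acidic phenol, and the bulky triisopropylsilyloxy group is a poor ortho-director, so only the position between the two methoxy groups stays open to the metalation that follows.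

Step 2
Reactants: 2 (3,5-dimethoxyphenoxy)triisopropylsilane; 3 4'-(benzyloxy)acetophenone
Product: 6 {4-[1-(4-(benzyloxy)phenyl)vinyl]-3,5-dimethoxyphenoxy}triisopropylsilane, via aryllithium 4 (not isolated), via tertiary carbinol 5 (not isolated)
Conditions: n-BuLi, THF, 0 °C to rt; 3, −78 °C to rt; H2O; crude with p-TsOH·H2O (cat.), toluene, rt
Reagents that add atoms: none
Why: Directed ortho-metalation places lithium between the two methoxy groups, the aryllithium adds 1,2 to the ketone, and acid-catalysed E1 dehydration of the doubly benzylic tertiary alcohol can only give the terminal 1,1-diarylethene.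

Step 3
Reactants: 6 {4-[1-(4-(benzyloxy)phenyl)vinyl]-3,5-dimethoxyphenoxy}triisopropylsilane
Product: 7 {4-[(1R)-1-(4-(benzyloxy)phenyl)ethyl]-3,5-dimethoxyphenoxy}triisopropylsilane
Conditions: [Ir(cod)(tBu-PHOX)][B(C6H3(CF3)2)4] (2 mol%, ligand hand as in the remark), H2 (50 bar), CH2Cl2, rt
Reagents that add atoms: none
Why: Iridium-catalysed asymmetric hydrogenation of a 1,1-diaryl terminal alkene: the 2,6-dimethoxyaryl ring is twisted out of the alkene plane while the 4-benzyloxyphenyl ring stays conjugated, so the chiral P,N-iridium hydride can tell the two flanks apart and should add H2 to one face, setting the (R) centre without touching the benzyl or silyl ether.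

Step 4
Reactants: 7 {4-[(1R)-1-(4-(benzyloxy)phenyl)ethyl]-3,5-dimethoxyphenoxy}triisopropylsilane
Product: 8 4-[(1R)-1-(4-(benzyloxy)phenyl)ethyl]-3,5-dimethoxyphenol
Conditions: TBAF, THF, 0 °C
Reagents that add atoms: none
Why: Fluoride-mediated desilylation frees the phenol for formylation and etherification, and the diarylmethine hydrogen is not acidic enough to be touched.

Step 5
Reactants: 8 4-[(1R)-1-(4-(benzyloxy)phenyl)ethyl]-3,5-dimethoxyphenol
Product: 9 3-[(1R)-1-(4-(benzyloxy)phenyl)ethyl]-6-hydroxy-2,4-dimethoxybenzaldehyde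
Conditions: MgCl2, Et3N, (CH2O)n, MeCN, reflux
Reagents that add atoms: paraformaldehyde (as formaldehyde), C=O
Why: Casnati–Skattebøl ortho-formylation, in which the magnesium phenoxide delivers formaldehyde to the ortho carbon and a second formaldehyde oxidises the benzylic alkoxide; the two free ring positions are equivalent and the para position is blocked, so a single aldehyde is expected.

Step 6
Reactants: 10 (S)-4-hydroxymandelic acid
Product: 11 benzyl (2S)-2-[4-(benzyloxy)phenyl]-2-hydroxyacetate
Conditions: BnBr (2.1 equiv), K2CO3, DMF, rt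
Reagents that add atoms: benzyl bromide, BrCc1ccccc1
Why: Williamson-type O-alkylation of the carboxylate and the phenoxide in one operation, while the secondary hydroxyl is not deprotonated by K2CO3 and the stereocentre is kept.

Step 7
Reactants: 9 3-[(1R)-1-(4-(benzyloxy)phenyl)ethyl]-6-hydroxy-2,4-dimethoxybenzaldehyde; 11 benzyl (2S)-2-[4-(benzyloxy)phenyl]-2-hydroxyacetate
Product: 12 benzyl (2R)-2-[4-(benzyloxy)phenyl]-2-{4-[(1R)-1-(4-(benzyloxy)phenyl)ethyl]-2-formyl-3,5-dimethoxyphenoxy}acetate
Conditions: PPh3, DIAD, toluene, 0 °C to rt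
Reagents that add atoms: none
Why: Mitsunobu reaction, in which the acidic salicylaldehyde phenol displaces the alkoxyphosphonium group in an SN2 step, so the (S) carbinol carbon becomes the (R) aryl ether carbon that will be C2.

Step 8
Reactants: 12 benzyl (2R)-2-[4-(benzyloxy)phenyl]-2-{4-[(1R)-1-(4-(benzyloxy)phenyl)ethyl]-2-formyl-3,5-dimethoxyphenoxy}acetate
Product: 13 (2R)-2-[4-(benzyloxy)phenyl]-2-{4-[(1R)-1-(4-(benzyloxy)phenyl)ethyl]-2-(hydroxymethyl)-3,5-dimethoxyphenoxy}ethanol
Conditions: i-Bu2AlH (excess), CH2Cl2, −78 to 0 °C; aq. potassium sodium tartrate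
Reagents that add atoms: none
Why: Hydride reduction of the ester and the aryl aldehyde under non-basic, low-temperature conditions should give the diol without epimerising the acidic C–H next to the ester.

Step 9
Reactants: 13 (2R)-2-[4-(benzyloxy)phenyl]-2-{4-[(1R)-1-(4-(benzyloxy)phenyl)ethyl]-2-(hydroxymethyl)-3,5-dimethoxyphenoxy}ethanol
Product: 14 3-[(1R)-1-(4-(benzyloxy)phenyl)ethyl]-6-{[(1R)-1-(4-(benzyloxy)phenyl)-2-oxoethyl]oxy}-2,4-dimethoxybenzaldehyde
Conditions: DMP (3 equiv), NaHCO3, CH2Cl2, 0 °C to rt; filtered and used at once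
Reagents that add atoms: none
Why: Dess–Martin oxidation turns both primary alcohols into aldehydes under buffered, near-neutral conditions, the mildest access to the configurationally sensitive 2-aryloxy-2-arylacetaldehyde, which is carried on without chromatography.

Step 10
Reactants: 14 3-[(1R)-1-(4-(benzyloxy)phenyl)ethyl]-6-{[(1R)-1-(4-(benzyloxy)phenyl)-2-oxoethyl]oxy}-2,4-dimethoxybenzaldehyde
Product: 15 (2R,3S,4S)-2-[4-(benzyloxy)phenyl]-6-[(1R)-1-(4-(benzyloxy)phenyl)ethyl]-5,7-dimethoxychromane-3,4-diol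
Conditions: SmI2 (0.1 M in THF, 2.5 equiv), t-BuOH (2 equiv), THF (0.01 M in 14), −78 °C; pH 7 phosphate buffer
Reagents that add atoms: none
Why: SmI2 should transfer one electron to the conjugated C4a aldehyde, the easier carbonyl to reduce and one that samarium can hold between the carbonyl oxygen, the 5-methoxy oxygen and O1; the benzylic ketyl then adds to the samarium-bound C3 aldehyde (or pairs with a second ketyl there), and a second electron gives a trivalent samarium diolate that is protonated on work-up. The closest known reaction type is the SmI2 pinacol cyclisation of 1,6-dialdehydes to cis-cyclohexane-1,2-diols. Ring C closes in a 6-exo-trig mode, C4 attacking the C3 carbonyl carbon through a half-chair transition state. At C3 the existing C2 centre decides: its aryl group lies pseudo-equatorial and the C3–O bond is placed anti to it (2,3-trans, 3S); at C4 the samarium ion bridging both oxygens forces the C4–O bond cis to the C3–O bond (4S), a pseudo-axial position that also avoids the 5-methoxy group. The step needs C–C bond formation to outrun both loss of the ring A aryloxide from a ketyl at C3 and epimerisation at C2; the ortho arrangement of the two carbonyl arms on ring A, the low temperature, the high dilution and the absence of base or stronger reductant additives are meant to secure this.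

Step 11
Reactants: 15 (2R,3S,4S)-2-[4-(benzyloxy)phenyl]-6-[(1R)-1-(4-(benzyloxy)phenyl)ethyl]-5,7-dimethoxychromane-3,4-diol
Product: 16 (2R,3R)-2-[4-(benzyloxy)phenyl]-6-[(1R)-1-(4-(benzyloxy)phenyl)ethyl]-3-hydroxy-5,7-dimethoxychroman-4-one
Conditions: DDQ (1.1 equiv), CH2Cl2, 0 °C to rt
Reagents that add atoms: none
Why: DDQ dehydrogenation of an electron-rich benzylic alcohol: hydride is taken from C4, whose cation is stabilised by its own hydroxyl and by the oxygens on C5, C7 and C8a, whereas the C3 carbinol is not benzylic and the C–H of the C6 side chain lies in the plane of ring A between two methoxy groups, out of conjugation.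

Step 12
Reactants: 16 (2R,3R)-2-[4-(benzyloxy)phenyl]-6-[(1R)-1-(4-(benzyloxy)phenyl)ethyl]-3-hydroxy-5,7-dimethoxychroman-4-one
Product: 17 (2R,3R)-3,5-dihydroxy-2-(4-hydroxyphenyl)-6-[(1R)-1-(4-hydroxyphenyl)ethyl]-7-methoxychroman-4-one
Conditions: BCl3 (excess), C6HMe5, CH2Cl2, −78 to 0 °C; MeOH, H2O
Reagents that add atoms: none
Why: Lewis-acid ether cleavage: BCl3 with pentamethylbenzene as cation scavenger removes both aryl benzyl ethers, and chelation of boron between the C4 carbonyl and the peri 5-methoxy oxygen directs demethylation to that ether alone, leaving the 7-methoxy group and the three stereocentres in place.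

Compound list
1 | 3,5-dimethoxyphenol | COc1cc(O)cc(OC)c1 | starting material
2 | (3,5-dimethoxyphenoxy)triisopropylsilane | COc1cc(O[Si](C(C)C)(C(C)C)C(C)C)cc(OC)c1 | intermediate
3 | 4'-(benzyloxy)acetophenone | CC(=O)c1ccc(OCc2ccccc2)cc1 | starting material
4 | [2,6-dimethoxy-4-(triisopropylsilyloxy)phenyl]lithium (aryllithium) | [Li]c1c(OC)cc(O[Si](C(C)C)(C(C)C)C(C)C)cc1OC | intermediate
5 | racemic 1-[4-(benzyloxy)phenyl]-1-[2,6-dimethoxy-4-(triisopropylsilyloxy)phenyl]ethanol (tertiary carbinol) | CC(O)(c1ccc(OCc2ccccc2)cc1)c1c(OC)cc(O[Si](C(C)C)(C(C)C)C(C)C)cc1OC | intermediate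
6 | {4-[1-(4-(benzyloxy)phenyl)vinyl]-3,5-dimethoxyphenoxy}triisopropylsilane | C=C(c1ccc(OCc2ccccc2)cc1)c1c(OC)cc(O[Si](C(C)C)(C(C)C)C(C)C)cc1OC | intermediate
7 | {4-[(1R)-1-(4-(benzyloxy)phenyl)ethyl]-3,5-dimethoxyphenoxy}triisopropylsilane | COc1cc(O[Si](C(C)C)(C(C)C)C(C)C)cc(OC)c1[C@H](C)c1ccc(OCc2ccccc2)cc1 | intermediate
8 | 4-[(1R)-1-(4-(benzyloxy)phenyl)ethyl]-3,5-dimethoxyphenol | COc1cc(O)cc(OC)c1[C@H](C)c1ccc(OCc2ccccc2)cc1 | intermediate
9 | 3-[(1R)-1-(4-(benzyloxy)phenyl)ethyl]-6-hydroxy-2,4-dimethoxybenzaldehyde | COc1cc(O)c(C=O)c(OC)c1[C@H](C)c1ccc(OCc2ccccc2)cc1 | intermediate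
10 | (S)-4-hydroxymandelic acid | OC(=O)[C@@H](O)c1ccc(O)cc1 | starting material
11 | benzyl (2S)-2-[4-(benzyloxy)phenyl]-2-hydroxyacetate | O=C(OCc1ccccc1)[C@@H](O)c1ccc(OCc2ccccc2)cc1 | intermediate
12 | benzyl (2R)-2-[4-(benzyloxy)phenyl]-2-{4-[(1R)-1-(4-(benzyloxy)phenyl)ethyl]-2-formyl-3,5-dimethoxyphenoxy}acetate | COc1cc(O[C@@H](C(=O)OCc2ccccc2)c2ccc(OCc3ccccc3)cc2)c(C=O)c(OC)c1[C@H](C)c1ccc(OCc2ccccc2)cc1 | intermediate
13 | (2R)-2-[4-(benzyloxy)phenyl]-2-{4-[(1R)-1-(4-(benzyloxy)phenyl)ethyl]-2-(hydroxymethyl)-3,5-dimethoxyphenoxy}ethanol | COc1cc(O[C@@H](CO)c2ccc(OCc3ccccc3)cc2)c(CO)c(OC)c1[C@H](C)c1ccc(OCc2ccccc2)cc1 | intermediate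
14 | 3-[(1R)-1-(4-(benzyloxy)phenyl)ethyl]-6-{[(1R)-1-(4-(benzyloxy)phenyl)-2-oxoethyl]oxy}-2,4-dimethoxybenzaldehyde (dialdehyde, precursor of the key step) | COc1cc(O[C@@H](C=O)c2ccc(OCc3ccccc3)cc2)c(C=O)c(OC)c1[C@H](C)c1ccc(OCc2ccccc2)cc1 | intermediate
15 | (2R,3S,4S)-2-[4-(benzyloxy)phenyl]-6-[(1R)-1-(4-(benzyloxy)phenyl)ethyl]-5,7-dimethoxychromane-3,4-diol (2,3-trans-3,4-cis) | COc1cc2c(c(OC)c1[C@H](C)c1ccc(OCc3ccccc3)cc1)[C@H](O)[C@H](O)[C@@H](c1ccc(OCc3ccccc3)cc1)O2 | intermediate
16 | (2R,3R)-2-[4-(benzyloxy)phenyl]-6-[(1R)-1-(4-(benzyloxy)phenyl)ethyl]-3-hydroxy-5,7-dimethoxychroman-4-one | COc1cc2c(c(OC)c1[C@H](C)c1ccc(OCc3ccccc3)cc1)C(=O)[C@H](O)[C@@H](c1ccc(OCc3ccccc3)cc1)O2 | intermediate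
17 | (2R,3R)-3,5-dihydroxy-2-(4-hydroxyphenyl)-6-[(1R)-1-(4-hydroxyphenyl)ethyl]-7-methoxychroman-4-one | COc1cc2c(c(O)c1[C@H](C)c1ccc(O)cc1)C(=O)[C@H](O)[C@@H](c1ccc(O)cc1)O2 | target

Total step count: 12.
Longest linear sequence: 11 steps (steps 1 to 5 and 7 to 12, from 3,5-dimethoxyphenol); the mandelate branch adds step 6.

Steps most likely to fail

Step 10. Electron transfer to the aliphatic C3 aldehyde may compete, and the ketyl formed there can expel the ring A aryloxide (reductive scission of the C2–O1 bond) before the C3–C4 bond forms; a loose transition state could also lower the facial selectivity at C3. The fallback avoids single-electron reduction altogether. Setting out from 14, both formyl groups are methylenated with salt-free Ph3P=CH2 (THF, −78 °C) to give the 2-vinylaryl 1-arylallyl ether F1. Ring-closing metathesis with second-generation Grubbs catalyst (CH2Cl2, 40 °C) then closes ring C across C3–C4 as the 2-aryl-2H-chromene (flav-3-ene) F2. OsO4 (cat.) with NMO in acetone–water should add both hydroxyl groups to the face anti to the C2 aryl group, the usual course for flav-3-enes, and the route is rejoined at 15.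

Step 3. The catalyst may not distinguish the two aryl flanks well enough (low enantiofacial discrimination), or hydrogen uptake at the hindered alkene may stall. The fallback trades asymmetric catalysis for resolution. From 6, hydrogenation with achiral [Ir(cod)(PCy3)(py)]PF6 (H2, CH2Cl2) gives the racemic silyl ether F3, and TBAF gives the racemic phenol F4. Preparative chromatography on a chiral stationary phase separates the enantiomers, and the (R)-enantiomer is 8.

Step 11. Hydride abstraction could occur at a wrong benzylic site (C2–H or the methine of the C6 side chain), the ketol could be dehydrogenated further towards the flavonol, or the acidic hydroquinone by-product could ionise the C4 hydroxyl. The fallback replaces the chemoselective oxidation by a protecting-group sequence. From 15, the less hindered equatorial C3 hydroxyl is silylated (TESCl, imidazole, CH2Cl2, −20 °C) to the 3-O-triethylsilyl ether F5. Dess–Martin oxidation of the remaining C4 carbinol gives the silylated ketol F6, and HF·pyridine in THF removes the silyl group and returns 16.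

Further compounds
F1 | step 10 | 1-{[(1S)-1-(4-(benzyloxy)phenyl)prop-2-en-1-yl]oxy}-4-[(1R)-1-(4-(benzyloxy)phenyl)ethyl]-3,5-dimethoxy-2-vinylbenzene (same spatial arrangement at the ether carbon as in 14) | COc1cc(O[C@@H](C=C)c2ccc(OCc3ccccc3)cc2)c(C=C)c(OC)c1[C@H](C)c1ccc(OCc2ccccc2)cc1
F2 | step 10 | (2S)-2-[4-(benzyloxy)phenyl]-6-[(1R)-1-(4-(benzyloxy)phenyl)ethyl]-5,7-dimethoxy-2H-chromene (same spatial arrangement at C2 as in 15) | COc1cc2c(c(OC)c1[C@H](C)c1ccc(OCc3ccccc3)cc1)C=C[C@@H](c1ccc(OCc3ccccc3)cc1)O2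
F3 | step 3 | racemic {4-[1-(4-(benzyloxy)phenyl)ethyl]-3,5-dimethoxyphenoxy}triisopropylsilane | COc1cc(O[Si](C(C)C)(C(C)C)C(C)C)cc(OC)c1C(C)c1ccc(OCc2ccccc2)cc1
F4 | step 3 | racemic 4-[1-(4-(benzyloxy)phenyl)ethyl]-3,5-dimethoxyphenol | COc1cc(O)cc(OC)c1C(C)c1ccc(OCc2ccccc2)cc1
F5 | step 11 | (2R,3S,4S)-2-[4-(benzyloxy)phenyl]-6-[(1R)-1-(4-(benzyloxy)phenyl)ethyl]-5,7-dimethoxy-3-(triethylsilyloxy)chroman-4-ol | COc1cc2c(c(OC)c1[C@H](C)c1ccc(OCc3ccccc3)cc1)[C@H](O)[C@H](O[Si](CC)(CC)CC)[C@@H](c1ccc(OCc3ccccc3)cc1)O2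
F6 | step 11 | (2R,3R)-2-[4-(benzyloxy)phenyl]-6-[(1R)-1-(4-(benzyloxy)phenyl)ethyl]-5,7-dimethoxy-3-(triethylsilyloxy)chroman-4-one | COc1cc2c(c(OC)c1[C@H](C)c1ccc(OCc3ccccc3)cc1)C(=O)[C@H](O[Si](CC)(CC)CC)[C@@H](c1ccc(OCc3ccccc3)cc1)O2
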